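**Retrosynthetic overview**
1. Target 14 ⇐ cation exchange and O-debenzylation of the 3'-O-benzyl tris-sulfate salt 12 ⇐ trisulfation of 3'-O-benzylrhamnetin 11, in which only 3-OH, 5-OH and 4'-OH are free.
2. 11 ⇐ removal of two MOM groups from flavonol 10 ⇐ Algar–Flynn–Oyamada oxidative cyclisation of 2'-hydroxychalcone 8.
3. 8 ⇐ Claisen–Schmidt aldol condensation (the key C–C bond, Cα–Cβ of the enone) of acetophenone 3 with benzaldehyde 6.
4. 3 ⇐ phloroacetophenone 1 (4'-O-Me, then 6'-O-MOM); 6 ⇐ protocatechualdehyde 4 (4-O-MOM, then 3-O-Bn).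
5. Ring order: rings A and B are bought as aromatics; the pyranone C ring is the only ring formed (step 6).

Assumption: the target has no stereocentre, so no stereocontrol is needed; it is delivered in the drawn free-acid form by a final cold cation exchange, with salt 13 as the storable form.

**Step 1**
Reactants: 1 2',4',6'-trihydroxyacetophenone
Product: 2 2',6'-dihydroxy-4'-methoxyacetophenone
Conditions: Me2SO4 (1.0 equiv), K2CO3 (1.0 equiv), acetone, rt to reflux, 5 h; chromatography
Reagents that add atoms: dimethyl sulfate, COS(=O)(=O)OC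
Why: Williamson O-methylation with one equivalent of base goes mainly to the 4'-OH, the most acidic and least hindered phenol (para to the acetyl group and not hydrogen-bonded to it); the minor 4',6'-dimethyl ether is separated.

**Step 2**
Reactants: 2 2',6'-dihydroxy-4'-methoxyacetophenone
Product: 3 2'-hydroxy-4'-methoxy-6'-(methoxymethoxy)acetophenone
Conditions: MOMCl (1.1 equiv), K2CO3 (2 equiv), acetone, 0 °C to rt
Reagents that add atoms: chloromethyl methyl ether, COCCl
Why: Williamson-type MOM etherification of one of two equivalent OH groups stops at the mono-ether because the remaining OH is locked in a strong hydrogen bond to the ketone.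

**Step 3**
Reactants: 4 3,4-dihydroxybenzaldehyde
Product: 5 3-hydroxy-4-(methoxymethoxy)benzaldehyde
Conditions: MOMCl (1.0 equiv), K2CO3 (1.0 equiv), acetone, 0 °C to rt; chromatography
Reagents that add atoms: chloromethyl methyl ether, COCCl
Why: The 4-OH (para to the formyl group) is much the more acidic phenol, so one equivalent of base gives the 4-phenoxide and regioselective Williamson-type mono-MOM etherification.

**Step 4**
Reactants: 5 3-hydroxy-4-(methoxymethoxy)benzaldehyde
Product: 6 3-(benzyloxy)-4-(methoxymethoxy)benzaldehyde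
Conditions: BnBr (1.2 equiv), K2CO3 (1.5 equiv), DMF, rt, 12 h
Reagents that add atoms: benzyl bromide, BrCc1ccccc1
Why: Williamson benzylation of the only remaining phenol.

**Step 5**
Reactants: 3 2'-hydroxy-4'-methoxy-6'-(methoxymethoxy)acetophenone; 6 3-(benzyloxy)-4-(methoxymethoxy)benzaldehyde
Product: 8 (E)-3-(benzyloxy)-2'-hydroxy-4'-methoxy-4,6'-bis(methoxymethoxy)chalcone, via aldol adduct 7 (not isolated)
Conditions: KOH (50% aq., 10 equiv), EtOH, rt, 24–48 h; then AcOH to pH 6 at 0 °C
Reagents that add atoms: none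
Why: Claisen–Schmidt crossed aldol condensation: the methyl ketone enolate adds to the non-enolisable aldehyde and E1cB dehydration gives the conjugated E-enone, with MOM and benzyl ethers stable to base.

**Step 6**
Reactants: 8 (E)-3-(benzyloxy)-2'-hydroxy-4'-methoxy-4,6'-bis(methoxymethoxy)chalcone
Product: 10 3'-(benzyloxy)-3-hydroxy-7-methoxy-5,4'-bis(methoxymethoxy)flavone, via trans-dihydroflavonol 9 (not isolated)
Conditions: 30% H2O2 (8 equiv), 2 M NaOH (aq., 8 equiv), MeOH/THF, 0 °C to rt, 12 h; then AcOH to pH 5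
Reagents that add atoms: hydrogen peroxide, OO
Why: Algar–Flynn–Oyamada reaction: oxa-Michael closure of the 2'-phenoxide, hydroxylation of the enolate by H2O2 and further oxidation of the dihydroflavonol give the flavonol with a free 3-OH, and the transient stereocentres disappear on aromatisation of the C ring.

**Step 7**
Reactants: 10 3'-(benzyloxy)-3-hydroxy-7-methoxy-5,4'-bis(methoxymethoxy)flavone
Product: 11 3'-O-benzylrhamnetin (3'-(benzyloxy)-3,5,4'-trihydroxy-7-methoxyflavone)
Conditions: HCl (ca. 1 M in MeOH), THF co-solvent, 50 °C, 2–3 h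
Reagents that add atoms: none
Why: Acid-catalysed acetal (MOM) solvolysis frees 5-OH and 4'-OH while the benzyl and methyl ethers are inert, leaving exactly the three hydroxyls that are to be sulfated.

**Step 8**
Reactants: 11 3'-O-benzylrhamnetin
Product: 12 tris(triethylammonium) 3'-O-benzylrhamnetin 3,5,4'-tri-O-sulfate
Conditions: SO3·NEt3 (18 equiv), Et3N (6 equiv), MeCN, 100 °C (sealed, microwave), 45 min; RP-C18, MeCN/aq. Et3NH·HCO3; lyophilise
Reagents that add atoms: sulfur trioxide–triethylamine complex, CC[N+](CC)(CC)S(=O)(=O)[O-]; triethylamine, CCN(CC)CC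
Why: O-sulfation by SO3 transfer from the amine complex, with large excess, base and heat to drive even the chelated 5-OH; the 3'-oxygen cannot react because it is benzylated.

**Step 9**
Reactants: 12 tris(triethylammonium) 3'-O-benzylrhamnetin 3,5,4'-tri-O-sulfate
Product: 13 tris(triethylammonium) rhamnetin 3,5,4'-tri-O-sulfate
Conditions: H2 (1 atm), 10% Pd/C, MeOH/H2O 4:1, rt, 2–4 h; filter, lyophilise
Reagents that add atoms: none
Why: Catalytic hydrogenolysis cleaves the benzyl ether under neutral conditions, which aryl sulfate salts and the tetrasubstituted chromone C2=C3 bond tolerate.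

**Step 10**
Reactants: 13 tris(triethylammonium) rhamnetin 3,5,4'-tri-O-sulfate
Product: 14 rhamnetin 3,5,4'-tri-O-sulfate (free acid)
Conditions: Dowex 50W-X8 (H+ form) column, H2O, 0–4 °C; freeze-dry at once, store at −20 °C
Reagents that add atoms: none
Why: Strong-acid cation exchange replaces Et3NH+ by H+, and working cold with immediate freeze-drying limits acid-catalysed desulfation.

**Compound list**
1 | 2',4',6'-trihydroxyacetophenone (phloroacetophenone) | CC(=O)c1c(O)cc(O)cc1O | starting material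
2 | 2',6'-dihydroxy-4'-methoxyacetophenone | CC(=O)c1c(O)cc(OC)cc1O | intermediate
3 | 2'-hydroxy-4'-methoxy-6'-(methoxymethoxy)acetophenone | CC(=O)c1c(O)cc(OC)cc1OCOC | intermediate
4 | 3,4-dihydroxybenzaldehyde (protocatechualdehyde) | O=Cc1ccc(O)c(O)c1 | starting material
5 | 3-hydroxy-4-(methoxymethoxy)benzaldehyde | O=Cc1ccc(OCOC)c(O)c1 | intermediate
6 | 3-(benzyloxy)-4-(methoxymethoxy)benzaldehyde | O=Cc1ccc(OCOC)c(OCc2ccccc2)c1 | intermediate
7 | aldol adduct, racemic 3-[3-(benzyloxy)-4-(methoxymethoxy)phenyl]-3-hydroxy-1-[2-hydroxy-4-methoxy-6-(methoxymethoxy)phenyl]propan-1-one | COCOc1cc(OC)cc(O)c1C(=O)CC(O)c1ccc(OCOC)c(OCc2ccccc2)c1 | intermediate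
8 | (E)-3-[3-(benzyloxy)-4-(methoxymethoxy)phenyl]-1-[2-hydroxy-4-methoxy-6-(methoxymethoxy)phenyl]prop-2-en-1-one (chalcone) | COCOc1cc(OC)cc(O)c1C(=O)/C=C/c1ccc(OCOC)c(OCc2ccccc2)c1 | intermediate
9 | trans-dihydroflavonol, racemic trans-2-[3-(benzyloxy)-4-(methoxymethoxy)phenyl]-3-hydroxy-7-methoxy-5-(methoxymethoxy)chroman-4-one ((2R,3R) enantiomer drawn) | COCOc1ccc(cc1OCc1ccccc1)[C@@H]1[C@@H](O)C(=O)c2c(OCOC)cc(OC)cc2O1 | intermediate
10 | 2-[3-(benzyloxy)-4-(methoxymethoxy)phenyl]-3-hydroxy-7-methoxy-5-(methoxymethoxy)-4H-chromen-4-one (flavonol) | COc1cc(OCOC)c2c(=O)c(O)c(-c3ccc(OCOC)c(OCc4ccccc4)c3)oc2c1 | intermediate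
11 | 3'-O-benzylrhamnetin, 2-[3-(benzyloxy)-4-hydroxyphenyl]-3,5-dihydroxy-7-methoxy-4H-chromen-4-one | COc1cc(O)c2c(=O)c(O)c(-c3ccc(O)c(OCc4ccccc4)c3)oc2c1 | intermediate
12 | tris(triethylammonium) 3'-O-benzylrhamnetin 3,5,4'-tri-O-sulfate | COc1cc(OS(=O)(=O)[O-])c2c(=O)c(OS(=O)(=O)[O-])c(-c3ccc(OS(=O)(=O)[O-])c(OCc4ccccc4)c3)oc2c1.CC[NH+](CC)CC.CC[NH+](CC)CC.CC[NH+](CC)CC | intermediate
13 | tris(triethylammonium) rhamnetin 3,5,4'-tri-O-sulfate | COc1cc(OS(=O)(=O)[O-])c2c(=O)c(OS(=O)(=O)[O-])c(-c3ccc(OS(=O)(=O)[O-])c(O)c3)oc2c1.CC[NH+](CC)CC.CC[NH+](CC)CC.CC[NH+](CC)CC | intermediate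
14 | rhamnetin 3,5,4'-tri-O-sulfate (achiral) | COc1cc(OS(=O)(=O)O)c2c(=O)c(OS(=O)(=O)O)c(-c3ccc(OS(=O)(=O)O)c(O)c3)oc2c1 | target

**Step count**
Total steps: 10. Longest linear sequence: 8 steps (steps 1, 2, 5, 6, 7, 8, 9, 10 from compound 1; the aldehyde branch, steps 3 and 4, joins at step 5 and is equally long).

**Three steps most likely to fail**

Step 8 (trisulfation). The 5-OH is chelated to the C4 carbonyl and may be sulfated only partly, giving mono- and disulfate mixtures that are hard to separate as salts. The fallback sets out from 11 and uses a protected sulfate diester instead of SO3 transfer. Treatment with 2,2,2-trichloroethyl chlorosulfate, Et3N and DMAP in THF (a stronger base for the 5-OH if needed) gives the neutral 3'-O-benzylrhamnetin 3,5,4'-tris(2,2,2-trichloroethyl sulfate) F4. This can be purified on silica and checked for complete 5-O-sulfation. Zn dust and HCO2NH4 in MeOH then remove the trichloroethyl groups to give triammonium 3'-O-benzylrhamnetin 3,5,4'-tri-O-sulfate F5. RP-C18 chromatography in triethylammonium bicarbonate buffer exchanges the cations, and the fallback comes back to the route at 12.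

Step 6 (Algar–Flynn–Oyamada). Chalcones with a 6'-alkoxy group can close five-membered to aurones instead of flavonols. The fallback sets out from 8 and separates ring closure from C3 oxygenation. NaOAc in refluxing EtOH isomerises 8 to the racemic flavanone 2-[3-(benzyloxy)-4-(methoxymethoxy)phenyl]-7-methoxy-5-(methoxymethoxy)chroman-4-one F1. I2 in pyridine at 90 °C dehydrogenates it to the flavone 2-[3-(benzyloxy)-4-(methoxymethoxy)phenyl]-7-methoxy-5-(methoxymethoxy)-4H-chromen-4-one F2. Dimethyldioxirane in acetone/CH2Cl2 (0 °C to rt) epoxidises C2=C3 to the racemic flavone 2,3-epoxide F3, which is not isolated and opens on contact with silica or a trace of TsOH to the 3-hydroxyflavone. The fallback comes back to the route at 10.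

Step 10 (free acid). Aryl hydrogen sulfates hydrolyse under their own acidity, the 5-O-sulfate most easily, so material may be lost while the aqueous acid is concentrated. The fallback sets out from 12 and reverses the order of the last two operations. Cold H+ exchange of 12 in aqueous MeCN gives 3'-O-benzylrhamnetin 3,5,4'-tris(hydrogen sulfate) F6, which is more lipophilic and easier to handle. Hydrogenolysis of the cold eluate (H2, Pd/C, t-BuOH/H2O) then forms the target with toluene as the only co-product, and a single freeze-drying follows. The fallback comes back to the route at 14. If the acid form cannot be kept, salt 13 is the practical end point.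

**Further compounds**
F1 | step 6 | racemic 2-[3-(benzyloxy)-4-(methoxymethoxy)phenyl]-7-methoxy-5-(methoxymethoxy)chroman-4-one (flavanone) | COCOc1ccc(cc1OCc1ccccc1)C1CC(=O)c2c(OCOC)cc(OC)cc2O1
F2 | step 6 | 2-[3-(benzyloxy)-4-(methoxymethoxy)phenyl]-7-methoxy-5-(methoxymethoxy)-4H-chromen-4-one (flavone) | COc1cc(OCOC)c2c(=O)cc(-c3ccc(OCOC)c(OCc4ccccc4)c3)oc2c1
F3 | step 6 | racemic 2,3-epoxide of flavone F2 (1a-aryl oxireno-fused chromanone, not isolated) | COCOc1ccc(cc1OCc1ccccc1)C12OC1C(=O)c1c(OCOC)cc(OC)cc1O2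
F4 | step 8 | 3'-O-benzylrhamnetin 3,5,4'-tris(2,2,2-trichloroethyl sulfate) | COc1cc(OS(=O)(=O)OCC(Cl)(Cl)Cl)c2c(=O)c(OS(=O)(=O)OCC(Cl)(Cl)Cl)c(-c3ccc(OS(=O)(=O)OCC(Cl)(Cl)Cl)c(OCc4ccccc4)c3)oc2c1
F5 | step 8 | triammonium 3'-O-benzylrhamnetin 3,5,4'-tri-O-sulfate | COc1cc(OS(=O)(=O)[O-])c2c(=O)c(OS(=O)(=O)[O-])c(-c3ccc(OS(=O)(=O)[O-])c(OCc4ccccc4)c3)oc2c1.[NH4+].[NH4+].[NH4+]
F6 | step 10 | 3'-O-benzylrhamnetin 3,5,4'-tris(hydrogen sulfate) | COc1cc(OS(=O)(=O)O)c2c(=O)c(OS(=O)(=O)O)c(-c3ccc(OS(=O)(=O)O)c(OCc4ccccc4)c3)oc2c1
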